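Wednesday's small charge of substrate gave a better percentage of target than Sunday's large one, and you want to know what the middle charge gives.

| flask | substrate | second nucleophile | gas | remark | time |
|---|---|---|---|---|---|
| Wednesday's | 0.23 M | 2.25 M | 99 mM (held) | run made earlier |  |
| Sunday's | 0.90 M | 2.25 M | 99 mM (held) | run made earlier |  |
| flask | 0.45 M | 2.25 M | 99 mM (held) |  | 20 h |

| run | time / h | target / % |
|---|---|---|
| Wednesday's | 0.200 | 14.5 |
| Wednesday's | 1.00 | 16.3 |
| Wednesday's | 4.00 | 12.4 |
| Wednesday's | 20.0 | 2.6 |
| Sunday's | 0.200 | 3.9 |
| Sunday's | 1.00 | 6.4 |
| Sunday's | 4.00 | 4.7 |
| Sunday's | 20.0 | 0.6 |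

(standard deviation of a reading: 0.3 percentage points)

- target is meant together with its crystals
- solid, in amounts per volume of the solution: crystals
- at the start none of first nucleophile is dissolved
- the numbers in the tables scatter with a standard deviation of 0.3 percentage points
- steps under discussion: substrate -> intermediate; first nucleophile + intermediate -> target; second nucleophile + intermediate -> other capture product; crystals <-> target; gas <-> first nucleophile; first nucleophile + target -> over-reaction product

* time up to 20 h at which target stands highest
* the amount of target, in percent of the substrate charged, at that time

Here is the odd thing. Sunday's run held 3.91 times Wednesday's substrate, yet at 0.200 h the two runs held 33.3 mM and 35.1 mM of target. Target in Sunday's run stood above Wednesday's by less than the charge did, so I read its early pace as set by first nucleophile dissolving from the gas. I replace that early curve by its mean over the first 0.200 h, taken across both runs: 171 mM h⁻¹.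

Now define the capture window: the time this mean supply needs to deliver a run's highest reading. Wednesday's is 0.219 h and Sunday's is 0.337 h. I assume the window grows with the logarithm of the charge, as the time a first-order flow from substrate stays above a fixed rate does, and interpolate on that logarithm, at 0.0861 h per unit. For the flask this gives 0.277 h, hence 47.4 mM of target, or 10.5 % of its charge.

The error of this reckoning: between 4.00 h and 20.0 h Wednesday's readings fall at 0.0976 h⁻¹, and at that pace a reading at 1.00 h sits about 9.30 % under what was made, so the windows may run short by up to that share. I expect the flask's top between the readings' 0.200 h and 1.00 h.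

The forecast, holding that “formation looks limited by first nucleophile dissolving from the gas”, gave 10.3 % at 0.75 h. The flask gives 10.4 % at 0.456 h.

    substrate → intermediate (k = 19.0 h⁻¹)
    first nucleophile + intermediate → target (k = 7600 M⁻¹ h⁻¹)
    second nucleophile + intermediate → other capture product (k = 14.0 M⁻¹ h⁻¹)
    crystals ⇌ target, rate k4*(cs4 - [target]) while solid is left; crystals form when [target] > cs4 (solubility = 0.330 M, k = 9.50 h⁻¹)
    gas ⇌ first nucleophile, rate k5*(csat - [first nucleophile]) (kL = 1.90 h⁻¹)
    first nucleophile + target → over-reaction product (k = 1.00 M⁻¹ h⁻¹)

The flask's own peak, divided by the mean supply, gives a window of 0.275 h against the 0.277 h reckoned. The window is a reckoned length, and the clock time of the flask's peak is longer. The neighbouring flask holds 0.18 M of substrate, with the other charges unchanged. Its window, extrapolated below Wednesday's charge, comes to 0.198 h, which means 33.9 mM of target, or 18.8 % of that charge. At its highest, target in that neighbouring flask reaches 19.9 %.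

The runs were computed from invented constants; the scatter is artificial.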